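Remark: the labdane numbering of the target (C1–C20) is used for every intermediate. α is the face of H-5 and β is the face of C20. The target 25 is 6α-acetoxy-2α,19-dihydroxylabda-8,13-dien-15,16-olide in the normal series (2R,4S,5R,6S,10S).

## The problem

- **Skeleton.** Compound 25 is a trans-decalin with two quaternary carbons, C4 and C10. Their axial groups (C19H2OH and C20H3) sit 1,3-diaxial on the β face.
- **Alkene.** The tetrasubstituted C8=C9 bond abuts C10 and carries C17 and the C11–C16 chain.
- **Stereocentres.** Five must be set: C2, C4, C5, C6 and C10. The axial pair C19/C20 can direct reagents at C5 and C6 to the α face. C2 is remote and equatorial, so it can influence the others only if it is physically tied to them.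
- **Oxygen pattern.** O2 is 1,4-related to C19 and to C5. Neither Robinson annulation (which gives O at C3) nor epoxy-polyene cyclisation (which gives O at C3) delivers it.
- **Acetate.** The acetate sits on the most hindered of the three hydroxyls (6α, next to C4), so O2 and O19 must be masked when it is introduced.
- **Butenolide.** It does not survive hydride, borane, ylide or strong base, so it must come last.
- **Enabling feature.** On ring A the C2–O bond and the C10–C9 bond are 1,3-cis (both α), and C9 bears C11. O2 and C11 can therefore be tied into a six-membered lactone.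
- **Retron.** Ring B (C8=C9 plus the H-5/O-6 pair) is a cyclohexa-1,4-diene (C5=C6, C8=C9) to which water has been added. That diene is the retron of an alkyne Diels–Alder reaction.

## Retrosynthesis

**25 ⇒ 21 + 22.** The C12–C13 bond is cut (B-alkyl Suzuki–Miyaura coupling) and the two silyl ethers of 24 are removed.
- A cut at C11–C12 would need an ambident butenolide nucleophile and an allylic electrophile prone to transposition.
- The C12–C13 cut uses commercial 4-bromofuran-2(5H)-one 22 and places the sensitive ring in the penultimate step.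
- The forward reaction must hydroborate only the vinyl group of 21 and must tolerate an acetate.

**21 ⇒ 17 ⇒ 15.**
- C12 is removed (Wittig), C11 is returned to the alcohol level, and O2/O19 are freed.
- The C5–H and C6–O bonds are then cut together (hydroboration–oxidation of C5=C6).
- This single syn addition sets C5 and C6, which a 6-ketone route would have to do in two operations. It must come from the α face, which the axial C19 and C20 of diene triol 15 enforce.

**15 ⇒ 14.** O2 is reconnected to C11 as a lactone and C19 is raised to the ester. One hydride step undoes both in the forward sense. Releasing the bridge lets ring A relax to the chair that the hydroboration needs.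

**14 ⇒ 13 (key).**
- The C9–C10 and C7–C8 bonds are cut (retro-Diels–Alder).
- An intermolecular version would have neither facial nor secure regiochemical control at the hindered C10. The O2–C11 tether supplies both.
- The precursor 13 is a monocyclic cyclohexene with two stereocentres. The product 14 is tricyclic and holds C10, the complete tetrasubstituted alkene and the C5=C6 handle.

**13 ⇒ 11 + 12; 11 ⇒ 9 ⇒ 7.**
- The ester C–O bond is cut to commercial but-2-ynoic acid 12.
- The C5–C6 bond is cut to a vinyl triflate (Stille coupling).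
- The triflate comes from enone 7 by conjugate reduction and trapping, which fixes the C5=C10 position without ambiguity because C4 is quaternary.

**7 ⇒ 6 ⇒ 5 ⇒ 4.** The C2–O bond is traced to enedione 5 (catalyst-controlled transfer hydrogenation of the unhindered enone carbonyl). Enedione 5 is traced to enone 4 by oxidation of its only γ-CH2. Reagent control is chosen because the Me and CO2Me groups on C4 differ too little to steer a hydride at C2.

**4 ⇒ 1 + 2.** The C3–C4 bond (Michael addition) and the C1=C10 bond (aldol condensation) are cut. All ten ring A carbons, including C18, C19 and C20, come from two commercial compounds. C4 is the one stereocentre set on an achiral substrate.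

## Roads not taken

**Alternative 1: Wieland–Miescher ketone (the obvious route).**
- Cut: the C4–C18 and C4–C19 bonds, with C8–C17 and C9–C11.
- Forward key step: amino-acid-catalysed Robinson annulation to (S)-Wieland–Miescher ketone A1. This is followed by reductive carboxylation and methylation at C4 and chain addition to the C9 ketone.
- Why not: A1 places oxygen at C3 and C9. O3 would have to be moved to C2 by a 1,2-transposition, and C6 is unfunctionalised. C8=C9 would arise from addition to a hindered ketone and a regiochemically open dehydration.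
- Every stereocentre and every oxygen costs its own operations. In the chosen plan three stereocentres and the alkene follow from two events.

**Alternative 2: polyene bicyclisation.**
- Cut: the C4–C5 and C9–C10 bonds.
- Forward key step: cationic or Cp2TiCl (trivalent titanium) opening of a terminal epoxy-polyene, giving a bicycle such as 3β-hydroxydrim-8(12)-en-11-yl acetate A2.
- Why not: both rings form at once, but oxygen ends at C3, the alkene ends exocyclic, and C2, C6 and C19 remain unactivated C–H positions.
- An allylic C6 oxygen in the chain would deactivate the central alkene. The gain in ring construction is lost in three selective oxidations.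

**Alternative 3: quinone Diels–Alder with ring B as the quinone.**
- Cut: the C1–C10 and C4–C5 bonds.
- Forward key step: enantioselective Lewis-acid-catalysed cycloaddition of 2,6-dimethyl-1,4-benzoquinone A3 with 2-(triisopropylsilyloxy)buta-1,3-diene A4 to give the cis-fused adduct A5.
- Merit: A5 has C8-Me, C10-Me, O6, O2 and a C9 carbonyl in place.
- Why not: C4 arrives as CH2, because a diene terminus with both C4 substituents cannot reach the s-cis form. C19 would then have to enter on the β face, syn to C20 and against the steric bias. C5 must be epimerised and C9 deoxygenated after chain addition. The chosen plan builds C4 first, where it is easy.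

Key step: step 8

Assumption: the hands of the catalysts in steps 1 and 3 are chosen to give (S)-3 and (5S)-6. Both antipodes of each catalyst are available.

## Steps

Step 1
Reactants: 1 methyl 2-methyl-3-oxopentanoate; 2 acrolein
Product: 4 methyl (S)-1,3-dimethyl-2-oxocyclohex-3-ene-1-carboxylate, via keto aldehyde 3 (not isolated)
Conditions: 9-O-(9-phenanthryl)cupreidine or its cupreine pseudo-enantiomer (10 mol %), CH2Cl2, −25 °C; then p-TsOH·H2O (20 mol %), PhMe, reflux, Dean–Stark
Reagents that add atoms: none
Why: Bifunctional cinchona-catalysed asymmetric Michael addition of an α-substituted β-keto ester to acrolein sets quaternary C4; the only possible intramolecular aldol condensation (C10 onto C1, six-membered ring) then closes ring A.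

Step 2
Reactants: 4 methyl (S)-1,3-dimethyl-2-oxocyclohex-3-ene-1-carboxylate
Product: 5 methyl (S)-1,3-dimethyl-2,5-dioxocyclohex-3-ene-1-carboxylate
Conditions: Pd(OH)2/C (5 mol %), t-BuOOH (5 equiv), K2CO3 (0.25 equiv), CH2Cl2, 4 → 24 °C
Reagents that add atoms: tert-butyl hydroperoxide, CC(C)(C)OO
Why: Known catalytic γ-oxidation of α,β-enones to 1,4-enediones; C2 is the only γ-methylene, and quaternary C4 blocks aromatisation of the product.

Step 3
Reactants: 5 methyl (S)-1,3-dimethyl-2,5-dioxocyclohex-3-ene-1-carboxylate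
Product: 6 methyl (1S,5S)-5-hydroxy-1,3-dimethyl-2-oxocyclohex-3-ene-1-carboxylate
Conditions: RuCl(p-cymene)[(S,S)-TsDPEN] (1 mol %), HCO2H/Et3N (5:2), CH2Cl2, 0 °C
Reagents that add atoms: none
Why: Asymmetric transfer hydrogenation, known on the 2,6,6-trimethyl analogue of 5, reduces only the unhindered C2 carbonyl; the catalyst tells the alkenyl side (C1) from the alkyl side (C3), so C2 is set by reagent control, O2 trans to C19.

Step 4
Reactants: 6 methyl (1S,5S)-5-hydroxy-1,3-dimethyl-2-oxocyclohex-3-ene-1-carboxylate
Product: 7 methyl (1S,5S)-1,3-dimethyl-2-oxo-5-(triethylsilyloxy)cyclohex-3-ene-1-carboxylate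
Conditions: Et3SiCl, imidazole, CH2Cl2, 0 °C
Reagents that add atoms: chlorotriethylsilane, CC[Si](Cl)(CC)CC
Why: Routine silylation; the free hydroxyl would quench the enolate of step 5 or be sulfonylated.

Step 5
Reactants: 7 methyl (1S,5S)-1,3-dimethyl-2-oxo-5-(triethylsilyloxy)cyclohex-3-ene-1-carboxylate
Product: 9 methyl (1S,5R)-1,3-dimethyl-5-(triethylsilyloxy)-2-(trifluoromethylsulfonyloxy)cyclohex-2-ene-1-carboxylate, via lithium enolate 8 (not isolated)
Conditions: LiBH(s-Bu)3, THF, −78 °C; then N-(5-chloro-2-pyridyl)bis(trifluoromethanesulfonimide), −78 → 0 °C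
Reagents that add atoms: N-(5-chloro-2-pyridyl)bis(trifluoromethanesulfonimide), Clc1ccc(nc1)N(S(=O)(=O)C(F)(F)F)S(=O)(=O)C(F)(F)F
Why: Conjugate reduction–triflation of a cyclohexenone with no extra β-substituent and a hindered carbonyl; hydride adds at C1 and the regiodefined C5=C10 enolate is trapped on oxygen (the C2 descriptor changes by priority only).

Step 6
Reactants: 9 methyl (1S,5R)-1,3-dimethyl-5-(triethylsilyloxy)-2-(trifluoromethylsulfonyloxy)cyclohex-2-ene-1-carboxylate
Product: 11 methyl (1S,5R)-2-ethenyl-5-hydroxy-1,3-dimethylcyclohex-2-ene-1-carboxylate, via triethylsilyl diene 10 (not isolated)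
Conditions: Bu3SnCH=CH2, Pd(PPh3)4 (5 mol %), LiCl, THF, reflux; then 1 M aq HCl, THF, 0 °C
Reagents that add atoms: tributyl(vinyl)stannane, C=C[Sn](CCCC)(CCCC)CCCC
Why: Stille vinylation, well known for 2,6,6-trisubstituted cyclohexenyl triflates, forms C5–C6; brief dilute acid removes the labile triethylsilyl group in the same flask.

Step 7
Reactants: 11 methyl (1S,5R)-2-ethenyl-5-hydroxy-1,3-dimethylcyclohex-2-ene-1-carboxylate; 12 but-2-ynoic acid
Product: 13 methyl (1S,5R)-5-(but-2-ynoyloxy)-2-ethenyl-1,3-dimethylcyclohex-2-ene-1-carboxylate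
Conditions: DCC, DMAP (cat.), CH2Cl2, 0 °C → rt
Reagents that add atoms: none
Why: Steglich esterification with retention at C2; acylation is preferred to an invertive esterification because O2 is homoallylic and substitution at C2 would compete with elimination.

Step 8
Reactants: 13 methyl (1S,5R)-5-(but-2-ynoyloxy)-2-ethenyl-1,3-dimethylcyclohex-2-ene-1-carboxylate
Product: 14 tricyclic dienyl lactone (C11(=O)–O–C2α bridge, C5=C6, C8=C9, 10β-Me, 4α-Me, 4β-CO2Me)
Conditions: PhMe (0.005 M), BHT (cat.), sealed vessel, 150 °C
Reagents that add atoms: none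
Why: Thermal intramolecular Diels–Alder reaction of the but-2-ynoate (C8≡C9, activated by the C11 carbonyl) with the s-cis diene C7=C6–C5=C10, concerted and suprafacial on both partners. The closest known reaction type is the ester-tethered cycloaddition of alkynoates of 2-vinylcyclohex-2-en-1-ols, which builds the same methyl-bearing quaternary carbon and 1,4-diene through a five-membered lactone; here the carbinol is one carbon further away and a six-membered lactone results. Two rings close: ring B by the [4+2] bond pair C7–C8/C9–C10, and the δ-lactone O2–C11–C9–C10–C1–C2 by the C9–C10 bond (four-atom tether, a 2-oxabicyclo[3.3.1]nonane together with ring A). C10 is the only new stereocentre and is fixed by C2: the tether reaches C10 only with O2 axial on the ring A half-chair, so C9 bonds to the face that carries O2 (α) and C20 is pushed to β. The regiochemistry (C9 to C10, C8 to C7) is enforced by the tether and agrees with the ortho preference of a dialkylated diene terminus for the acyl-bearing alkyne carbon. An alkyne raises no endo/exo question, and the product holds C8=C9 with C17 and C11 in place and C5=C6 for step 10. The cycloaddition must outrun the [1,5]-hydrogen shift from C20 to C7 and intermolecular addition; the activated alkyne, high dilution and a radical inhibitor serve this.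

Step 9
Reactants: 14 tricyclic dienyl lactone
Product: 15 12,13,14,15,16-pentanorlabda-5,8-diene-2α,11,19-triol
Conditions: LiAlH4, THF, 0 °C → reflux; then H2O, aq NaOH
Reagents that add atoms: none
Why: Hydride reduction of the lactone (1,2-mode, the β-carbon being fully substituted) and of the C19 ester in one step; opening the bridge lets ring A flip to the chair with O2 equatorial and C19/C20 axial.

Step 10
Reactants: 15 12,13,14,15,16-pentanorlabda-5,8-diene-2α,11,19-triol
Product: 17 12,13,14,15,16-pentanorlabd-8-ene-2α,6α,11,19-tetraol (5α-H), via C6 borane 16 (not isolated)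
Conditions: BH3·THF (excess), THF, 0 °C → rt; then NaOH, H2O2, 0 °C
Reagents that add atoms: hydrogen peroxide, OO
Why: Hydroboration–oxidation, syn, with boron at the less substituted C6; axial C19 and C20 flank C5 on the β face, so H-5 and O-6 both arrive α (trans-decalin, 6α-OH) as with 4,4-dimethyl-5-ene steroids; the tetrasubstituted C8=C9 is inert.

Step 11
Reactants: 17 12,13,14,15,16-pentanorlabd-8-ene-2α,6α,11,19-tetraol
Product: 18 2α,6α,19-trihydroxy-12,13,14,15,16-pentanorlabd-8-en-11-al
Conditions: MnO2 (activated), CH2Cl2/THF, rt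
Reagents that add atoms: none
Why: MnO2 oxidises only the allylic C11 alcohol; the three saturated alcohols are untouched.

Step 12
Reactants: 18 2α,6α,19-trihydroxy-12,13,14,15,16-pentanorlabd-8-en-11-al
Product: 19 2α,19-bis(tert-butyldimethylsilyloxy)-6α-hydroxy-12,13,14,15,16-pentanorlabd-8-en-11-al
Conditions: t-BuMe2SiCl (2.3 equiv), imidazole, DMF, 0 °C → rt
Reagents that add atoms: tert-butyldimethylsilyl chloride, CC(C)(C)[Si](C)(C)Cl
Why: Rate-selective silylation: primary O19 and unhindered equatorial O2 react before O6, which is crowded by C4 and its equatorial C18.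

Step 13
Reactants: 19 2α,19-bis(tert-butyldimethylsilyloxy)-6α-hydroxy-12,13,14,15,16-pentanorlabd-8-en-11-al
Product: 20 2α,19-bis(tert-butyldimethylsilyloxy)-13,14,15,16-tetranorlabda-8,11-dien-6α-ol
Conditions: Ph3PCH3Br, KN(SiMe3)2 (3 equiv each), THF, 0 °C → rt
Reagents that add atoms: methyltriphenylphosphonium bromide, C[P+](c1ccccc1)(c1ccccc1)c1ccccc1.[Br-]
Why: Wittig methylenation, known for equally hindered 2,6,6-trisubstituted cyclohexenecarbaldehydes; it is run before acetylation so that excess ylide meets only an alkoxide.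

Step 14
Reactants: 20 2α,19-bis(tert-butyldimethylsilyloxy)-13,14,15,16-tetranorlabda-8,11-dien-6α-ol
Product: 21 6α-acetoxy-2α,19-bis(tert-butyldimethylsilyloxy)-13,14,15,16-tetranorlabda-8,11-diene
Conditions: Ac2O, DMAP, pyridine, CH2Cl2, rt
Reagents that add atoms: acetic anhydride, CC(=O)OC(C)=O
Why: DMAP-catalysed acetylation of the only free hydroxyl.

Step 15
Reactants: 21 6α-acetoxy-2α,19-bis(tert-butyldimethylsilyloxy)-13,14,15,16-tetranorlabda-8,11-diene; 22 4-bromofuran-2(5H)-one
Product: 24 6α-acetoxy-2α,19-bis(tert-butyldimethylsilyloxy)labda-8,13-dien-15,16-olide, via B-alkyl-9-BBN 23 (not isolated)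
Conditions: 9-BBN-H, THF, rt; then 22, PdCl2(dppf) (5 mol %), AsPh3, Cs2CO3, DMF/H2O, rt
Reagents that add atoms: none
Why: 9-BBN adds only to the monosubstituted, sterically twisted vinyl group with boron at C12; B-alkyl Suzuki–Miyaura coupling with a 4-halofuranone is a known way to 4-alkylbutenolides and forms C12–C13 at room temperature.

Step 16
Reactants: 24 6α-acetoxy-2α,19-bis(tert-butyldimethylsilyloxy)labda-8,13-dien-15,16-olide
Product: 25 6α-acetoxy-2α,19-dihydroxylabda-8,13-dien-15,16-olide (target)
Conditions: HF·pyridine, pyridine/THF, 0 °C → rt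
Reagents that add atoms: none
Why: Buffered fluoride cleaves both silyl ethers without touching the acetate or butenolide; O6 (α) and O19 (β) lie on opposite faces, so acetyl migration is not expected.

## Compound list

1 | methyl 2-methyl-3-oxopentanoate | CCC(=O)C(C)C(=O)OC | starting material
2 | acrolein | C=CC=O | starting material
3 | methyl (S)-2-methyl-3-oxo-2-(3-oxopropyl)pentanoate | O=CCC[C@](C)(C(=O)OC)C(=O)CC | intermediate
4 | methyl (S)-1,3-dimethyl-2-oxocyclohex-3-ene-1-carboxylate | O=C1C(C)=CCC[C@]1(C)C(=O)OC | intermediate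
5 | methyl (S)-1,3-dimethyl-2,5-dioxocyclohex-3-ene-1-carboxylate | O=C1C(C)=CC(=O)C[C@]1(C)C(=O)OC | intermediate
6 | methyl (1S,5S)-5-hydroxy-1,3-dimethyl-2-oxocyclohex-3-ene-1-carboxylate | O=C1C(C)=C[C@@H](O)C[C@]1(C)C(=O)OC | intermediate
7 | methyl (1S,5S)-1,3-dimethyl-2-oxo-5-(triethylsilyloxy)cyclohex-3-ene-1-carboxylate | O=C1C(C)=C[C@@H](O[Si](CC)(CC)CC)C[C@]1(C)C(=O)OC | intermediate
8 | lithium C5=C10 enolate of the 1,4-reduced 7 | [Li+].[O-]C1=C(C)C[C@@H](O[Si](CC)(CC)CC)C[C@]1(C)C(=O)OC | intermediate
9 | methyl (1S,5R)-1,3-dimethyl-5-(triethylsilyloxy)-2-(trifluoromethylsulfonyloxy)cyclohex-2-ene-1-carboxylate | O=S(=O)(OC1=C(C)C[C@@H](O[Si](CC)(CC)CC)C[C@]1(C)C(=O)OC)C(F)(F)F | intermediate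
10 | methyl (1S,5R)-2-ethenyl-1,3-dimethyl-5-(triethylsilyloxy)cyclohex-2-ene-1-carboxylate | C=CC1=C(C)C[C@@H](O[Si](CC)(CC)CC)C[C@]1(C)C(=O)OC | intermediate
11 | methyl (1S,5R)-2-ethenyl-5-hydroxy-1,3-dimethylcyclohex-2-ene-1-carboxylate | C=CC1=C(C)C[C@@H](O)C[C@]1(C)C(=O)OC | intermediate
12 | but-2-ynoic acid | CC#CC(=O)O | starting material
13 | methyl (1S,5R)-5-(but-2-ynoyloxy)-2-ethenyl-1,3-dimethylcyclohex-2-ene-1-carboxylate | C=CC1=C(C)C[C@@H](OC(=O)C#CC)C[C@]1(C)C(=O)OC | intermediate
14 | methyl 12,13,14,15,16-pentanorlabda-5,8-dien-11,2α-olid-19-oate (tricyclic lactone) | C1C(C)=C3[C@@]2(C)C[C@@H](OC3=O)C[C@](C)(C(=O)OC)C2=C1 | intermediate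
15 | 12,13,14,15,16-pentanorlabda-5,8-diene-2α,11,19-triol | C1C(C)=C(CO)[C@@]2(C)C[C@@H](O)C[C@](C)(CO)C2=C1 | intermediate
16 | 6α-boryl-5α-H adduct of 15 (drawn as the C6–BH2 compound) | B[C@H]1CC(C)=C(CO)[C@@]2(C)C[C@@H](O)C[C@](C)(CO)[C@H]12 | intermediate
17 | 12,13,14,15,16-pentanorlabd-8-ene-2α,6α,11,19-tetraol | O[C@H]1CC(C)=C(CO)[C@@]2(C)C[C@@H](O)C[C@](C)(CO)[C@H]12 | intermediate
18 | 2α,6α,19-trihydroxy-12,13,14,15,16-pentanorlabd-8-en-11-al | O[C@H]1CC(C)=C(C=O)[C@@]2(C)C[C@@H](O)C[C@](C)(CO)[C@H]12 | intermediate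
19 | 2α,19-bis(tert-butyldimethylsilyloxy)-6α-hydroxy-12,13,14,15,16-pentanorlabd-8-en-11-al | O[C@H]1CC(C)=C(C=O)[C@@]2(C)C[C@@H](O[Si](C)(C)C(C)(C)C)C[C@](C)(CO[Si](C)(C)C(C)(C)C)[C@H]12 | intermediate
20 | 2α,19-bis(tert-butyldimethylsilyloxy)-13,14,15,16-tetranorlabda-8,11-dien-6α-ol | O[C@H]1CC(C)=C(C=C)[C@@]2(C)C[C@@H](O[Si](C)(C)C(C)(C)C)C[C@](C)(CO[Si](C)(C)C(C)(C)C)[C@H]12 | intermediate
21 | 6α-acetoxy-2α,19-bis(tert-butyldimethylsilyloxy)-13,14,15,16-tetranorlabda-8,11-diene | CC(=O)O[C@H]1CC(C)=C(C=C)[C@@]2(C)C[C@@H](O[Si](C)(C)C(C)(C)C)C[C@](C)(CO[Si](C)(C)C(C)(C)C)[C@H]12 | intermediate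
22 | 4-bromofuran-2(5H)-one | O=C1C=C(Br)CO1 | starting material
23 | C12 B-alkyl-9-borabicyclo[3.3.1]nonane from 21 | CC(=O)O[C@H]1CC(C)=C(CCB3C4CCCC3CCC4)[C@@]2(C)C[C@@H](O[Si](C)(C)C(C)(C)C)C[C@](C)(CO[Si](C)(C)C(C)(C)C)[C@H]12 | intermediate
24 | 6α-acetoxy-2α,19-bis(tert-butyldimethylsilyloxy)labda-8,13-dien-15,16-olide | CC(=O)O[C@H]1CC(C)=C(CCC3=CC(=O)OC3)[C@@]2(C)C[C@@H](O[Si](C)(C)C(C)(C)C)C[C@](C)(CO[Si](C)(C)C(C)(C)C)[C@H]12 | intermediate
25 | 6α-acetoxy-2α,19-dihydroxylabda-8,13-dien-15,16-olide | CC(=O)O[C@H]1CC(C)=C(CCC2=CC(=O)OC2)[C@@]2(C)C[C@@H](O)C[C@](C)(CO)[C@H]12 | target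

## Step count and least certain steps

Total step count: 16. Longest linear sequence: 16 steps, from 1 to 25.

**Step 8 (key step).**
- What may go wrong: the cycloaddition may be too slow. The reactive conformer needs O2 axial, syn to the pseudoaxial C18, and the less stable s-cis rotamer of the ester. The [1,5]-hydrogen shift from C20, thermal loss of but-2-ynoic acid across C1–C2, or oligomerisation could then take over.
- Fallback: it sets out from 11, which is esterified with 3-(p-tolylsulfonyl)propiolic acid (DCC) to the sulfonylpropiolate F1.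
- The doubly activated alkyne of F1 should cycloadd at or near room temperature to the C8-sulfonyl lactone F2.
- Addition–elimination with Me2CuLi then replaces the sulfonyl group by C17 and returns to the route at 14.

**Step 1.**
- What may go wrong: low enantioselectivity, because the enol geometry of an acyclic α-methyl β-keto ester is not fixed, unlike that of the cyclic donors for which the reaction is best known.
- Fallback: it sets out from 1 and 2. Achiral amine catalysis and the same condensation give the racemic enone F3, and step 2 gives the racemic enedione F4.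
- The catalyst-controlled reduction of step 3 is then used as a divergent reaction on the racemate. It gives 6 and its (1R,5S)-diastereomer F5, which are separated by chromatography.
- The route is rejoined at 6, at the price of half the material.

**Step 3.**
- What may go wrong: conjugate reduction of the electron-poor C1=C10 bond, redox isomerisation of the allylic alcohol to the saturated dione, or a mismatch between catalyst and C4.
- Fallback: it sets out from 5. Zn/AcOH saturates the alkene to the dione F6 (a mixture at C10, which is erased later).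
- An NADPH-dependent ketoreductase of the short-chain dehydrogenase class (the type that reduces the 2,2,6-trimethyl analogue at the same carbonyl) gives the ketol F7.
- Et3SiCl gives the silyl ether F8. KN(SiMe3)2 and the triflimide reagent of step 5 return to the route at 9.

**Step 10.**
- What may go wrong: sluggish addition to an alkene flanked by two quaternary carbons, and erosion of facial selectivity if a C19 alkoxyborane delivers boron on the β face.
- Fallback: it sets out from 15, which is fully silylated (t-BuMe2SiOTf, 2,6-lutidine) to the tris(silyl ether) F9. No alkoxyborane can then form, and the β face is bulkier.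
- Hydroboration–oxidation gives the 6α-alcohol F10, and acetylation gives F11.
- DDQ oxidises the allylic silyl ether directly to the enal acetate F12. Wittig methylenation at low temperature returns to the route at 21.

**Step 15.**
- What may go wrong: base-induced hydrolysis or ring opening of 22 before transmetalation, and protodeboronation of 23.
- Fallback: it sets out from 21. Treatment with 9-BBN-H and then NaBO3 gives the C12 alcohol F13, and I2/PPh3/imidazole gives the iodide F14.
- Zinc insertion (Zn, LiCl) gives the alkylzinc iodide F15. Base-free Negishi coupling with 22, under a zerovalent palladium catalyst generated from PdCl2(dppf), returns to the route at 24.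

## Further compounds

F1 | step 8 | methyl (1S,5R)-2-ethenyl-1,3-dimethyl-5-[3-(p-tolylsulfonyl)prop-2-ynoyloxy]cyclohex-2-ene-1-carboxylate | C=CC1=C(C)C[C@@H](OC(=O)C#CS(=O)(=O)c2ccc(C)cc2)C[C@]1(C)C(=O)OC
F2 | step 8 | analogue of 14 with p-tolylsulfonyl in place of C17 on C8 | C1C(=C3[C@@]2(C)C[C@@H](OC3=O)C[C@](C)(C(=O)OC)C2=C1)S(=O)(=O)c1ccc(C)cc1
F3 | step 1 | racemic methyl 1,3-dimethyl-2-oxocyclohex-3-ene-1-carboxylate | O=C1C(C)=CCCC1(C)C(=O)OC
F4 | step 1 | racemic methyl 1,3-dimethyl-2,5-dioxocyclohex-3-ene-1-carboxylate | O=C1C(C)=CC(=O)CC1(C)C(=O)OC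
F5 | step 1 | methyl (1R,5S)-5-hydroxy-1,3-dimethyl-2-oxocyclohex-3-ene-1-carboxylate | O=C1C(C)=C[C@@H](O)C[C@@]1(C)C(=O)OC
F6 | step 3 | methyl (1S)-1,3-dimethyl-2,5-dioxocyclohexane-1-carboxylate (C3 epimers) | O=C1C(C)CC(=O)C[C@]1(C)C(=O)OC
F7 | step 3 | methyl (1S,5R)-5-hydroxy-1,3-dimethyl-2-oxocyclohexane-1-carboxylate (C3 epimers) | O=C1C(C)C[C@@H](O)C[C@]1(C)C(=O)OC
F8 | step 3 | methyl (1S,5R)-1,3-dimethyl-2-oxo-5-(triethylsilyloxy)cyclohexane-1-carboxylate (C3 epimers) | O=C1C(C)C[C@@H](O[Si](CC)(CC)CC)C[C@]1(C)C(=O)OC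
F9 | step 10 | 2α,11,19-tris(tert-butyldimethylsilyloxy)-12,13,14,15,16-pentanorlabda-5,8-diene | C1C(C)=C(CO[Si](C)(C)C(C)(C)C)[C@@]2(C)C[C@@H](O[Si](C)(C)C(C)(C)C)C[C@](C)(CO[Si](C)(C)C(C)(C)C)C2=C1
F10 | step 10 | 2α,11,19-tris(tert-butyldimethylsilyloxy)-12,13,14,15,16-pentanorlabd-8-en-6α-ol | O[C@H]1CC(C)=C(CO[Si](C)(C)C(C)(C)C)[C@@]2(C)C[C@@H](O[Si](C)(C)C(C)(C)C)C[C@](C)(CO[Si](C)(C)C(C)(C)C)[C@H]12
F11 | step 10 | 6α-acetate of F10 | CC(=O)O[C@H]1CC(C)=C(CO[Si](C)(C)C(C)(C)C)[C@@]2(C)C[C@@H](O[Si](C)(C)C(C)(C)C)C[C@](C)(CO[Si](C)(C)C(C)(C)C)[C@H]12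
F12 | step 10 | 6α-acetoxy-2α,19-bis(tert-butyldimethylsilyloxy)-12,13,14,15,16-pentanorlabd-8-en-11-al | CC(=O)O[C@H]1CC(C)=C(C=O)[C@@]2(C)C[C@@H](O[Si](C)(C)C(C)(C)C)C[C@](C)(CO[Si](C)(C)C(C)(C)C)[C@H]12
F13 | step 15 | 6α-acetoxy-2α,19-bis(tert-butyldimethylsilyloxy)-13,14,15,16-tetranorlabd-8-en-12-ol | CC(=O)O[C@H]1CC(C)=C(CCO)[C@@]2(C)C[C@@H](O[Si](C)(C)C(C)(C)C)C[C@](C)(CO[Si](C)(C)C(C)(C)C)[C@H]12
F14 | step 15 | the corresponding C12 iodide | CC(=O)O[C@H]1CC(C)=C(CCI)[C@@]2(C)C[C@@H](O[Si](C)(C)C(C)(C)C)C[C@](C)(CO[Si](C)(C)C(C)(C)C)[C@H]12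
F15 | step 15 | the corresponding C12 alkylzinc iodide | CC(=O)O[C@H]1CC(C)=C(CC[Zn]I)[C@@]2(C)C[C@@H](O[Si](C)(C)C(C)(C)C)C[C@](C)(CO[Si](C)(C)C(C)(C)C)[C@H]12
A1 | alternative 1 | (S)-Wieland–Miescher ketone | C[C@]12CCC(=O)C=C1CCCC2=O
A2 | alternative 2 | 3β-hydroxydrim-8(12)-en-11-yl acetate | C1CC(=C)[C@H](COC(C)=O)[C@@]2(C)CC[C@H](O)C(C)(C)[C@H]12
A3 | alternative 3 | 2,6-dimethyl-1,4-benzoquinone | CC1=CC(=O)C=C(C)C1=O
A4 | alternative 3 | 2-(triisopropylsilyloxy)buta-1,3-diene | C=CC(=C)O[Si](C(C)C)(C(C)C)C(C)C
A5 | alternative 3 | cis-fused adduct (C6 and C9 ketones, C7=C8, 8-Me, 10β-Me, 5β-H, C2 silyl enol ether) | O=C1C=C(C)C(=O)[C@@]2(C)CC(O[Si](C(C)C)(C(C)C)C(C)C)=CC[C@@H]12
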